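**Retrosynthetic overview**

1. Numbering (daucane): ring A = C1(15‑Me)–C2–C3–C4(iPr, OH)–C5; ring B = C1–C5–C6–C7–C8(14‑Me, OH)–C9–C10; α = face of H‑5, β = face of the C1 methyl.
2. Target ⇐ 6,9‑diketone 24 (angelates on O6/O10 last; C6 by O4‑directed reduction, C9 by face‑selective reduction) ⇐ retro‑aldol cleavage of C5–C9 in cyclobutane 22 ⇐ intramolecular [2+2] photocycloaddition of monocyclic enol carbonate 21, which forms C5–C1 and C9–C10.
3. Enabling feature: in ring B the oxygens on C6 and C9 are 1,4‑related, with ring‑fusion carbon C5 next to C6 and a tertiary hydroxyl on C8 next to C9. C5–C6–C7–C8–C9 is therefore a 4‑hydroxycyclopentane‑1,3‑dione ring enlarged by C1 and C10, and O8 can be tied to the C9 enol oxygen as a carbonate that fixes enol regiochemistry and π‑face.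
4. 21 ⇐ Claisen closure (C5–C9) of keto ester 17 ⇐ pyruvate Mukaiyama aldol (C7–C8, sets C8) of methyl ketone 13 ⇐ ozonolytic ring opening of (R)‑terpinen‑4‑ol, whose ten carbons become C1–C6, C11–C13 and C15 and whose carbinol stereocentre becomes C4.
5. Ring order: dione ring (step 7), then ring A and the cyclobutane together (step 9), then ring B by two‑carbon ring expansion (step 10).

Key step: step 9

Assumption: (R)‑(−)‑terpinen‑4‑ol is used enantiomerically pure (commercial material of lower optical purity would first be enriched), and the copper–bisoxazoline aldol is taken to show the same facial sense as with simple enol silanes.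
Remark: compounds 9, 12, 13, 15, 17, 18, 19 and 21 are E/Z mixtures at the C1=C10 enol ether; their SMILES leave this double bond open because step 9 is stereoconvergent.

**Route**

Step 1
Reactants: 1 (R)‑terpinen‑4‑ol; 2 triethylsilyl trifluoromethanesulfonate
Product: 3 triethylsilyl ether of 1
Conditions: Et3SiOTf, 2,6‑lutidine, CH2Cl2, −78 → 0 °C
Reagents that add atoms: triethylsilyl trifluoromethanesulfonate, CC[Si](CC)(CC)OS(=O)(=O)C(F)(F)F
Why: Silylation of a hindered tertiary alcohol with a silyl triflate is routine, and the ether blocks retro‑aldol and dehydration of the later β‑oxygenated carbonyl unit at C4, whose configuration is carried unchanged from 1.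

Step 2
Reactants: 3; 4 ozone; 5 methanol
Product: 7 methyl (R)‑6‑oxo‑3‑(propan‑2‑yl)‑3‑(triethylsilyloxy)heptanoate, via methoxy hydroperoxide 6 (not isolated)
Conditions: O3, CH2Cl2/MeOH (5:1), NaHCO3, −78 °C; then Ac2O, Et3N, CH2Cl2, 0 °C → rt
Reagents that add atoms: ozone, [O-][O+]=O; methanol, CO
Why: Ozonolysis of the trisubstituted ring alkene in methanol (Criegee mechanism) should leave the methyl ketone at C1 and trap the carbonyl oxide of the former CH carbon (C6) as the α‑methoxy hydroperoxide, which Ac2O/Et3N dehydrates to the methyl ester, so the two ends are differentiated in one flask and no stereocentre is touched.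

Step 3
Reactants: 7; 8 (benzyloxymethyl)triphenylphosphonium chloride
Product: 9 methyl (R)‑7‑(benzyloxy)‑6‑methyl‑3‑(propan‑2‑yl)‑3‑(triethylsilyloxy)hept‑6‑enoate (E/Z mixture)
Conditions: 8, KN(SiMe3)2, THF, −78 → 0 °C; then 7, 0 °C → rt
Reagents that add atoms: (benzyloxymethyl)triphenylphosphonium chloride, [Cl-].c1ccc(cc1)[P+](COCc1ccccc1)(c1ccccc1)c1ccccc1
Why: Wittig alkoxymethylenation of the methyl ketone installs the enol ether C1(Me)=C10H–OBn and thereby brings in C10 with its oxygen, the ester being inert to the ylide under these conditions.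

Step 4
Reactants: 9; 10 N,O‑dimethylhydroxylamine hydrochloride; 11 methylmagnesium bromide
Product: 13 (R)‑8‑(benzyloxy)‑7‑methyl‑4‑(propan‑2‑yl)‑4‑(triethylsilyloxy)oct‑7‑en‑2‑one, via Weinreb amide 12 (not isolated)
Conditions: MeNH(OMe)·HCl (1.5 equiv), MeMgBr (5 equiv), THF, −15 → 0 °C
Reagents that add atoms: methylmagnesium bromide, C[Mg]Br
Why: One‑pot Weinreb ketone synthesis: the magnesium amide formed in situ converts the ester into the Weinreb amide, whose chelated tetrahedral adduct with MeMgBr stops the addition at the ketone, the new methyl group being C7.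

Step 5
Reactants: 13; 14 chlorotrimethylsilane
Product: 15 2‑(trimethylsilyloxy)‑1‑ene enol silane of 13
Conditions: LiN(iPr)2, THF, −78 °C; then Me3SiCl; non‑aqueous work‑up
Reagents that add atoms: chlorotrimethylsilane, C[Si](C)(C)Cl
Why: Kinetic deprotonation takes the methyl group rather than the neopentyl‑type C5 methylene next to quaternary C4, so O‑silylation gives the terminal enol silane needed for the Mukaiyama aldol.

Step 6
Reactants: 15; 16 methyl pyruvate
Product: 17 methyl (2S,6R)‑10‑(benzyloxy)‑2,9‑dimethyl‑4‑oxo‑6‑(propan‑2‑yl)‑6‑(triethylsilyloxy)‑2‑(trimethylsilyloxy)dec‑9‑enoate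
Conditions: Cu(OTf)2 (10 mol %), (S,S)‑2,2'‑isopropylidenebis(4‑tert‑butyl‑2‑oxazoline) (11 mol %), methyl pyruvate (2 equiv), THF, −78 °C; NaHCO3 work‑up without acid
Reagents that add atoms: methyl pyruvate, COC(=O)C(C)=O
Why: Catalytic enantioselective Mukaiyama aldol addition to a pyruvate ester, in which the bisoxazoline complex of divalent copper chelates both pyruvate carbonyls and shields the re face so that the enol silane adds to the si face and sets C8 as S with silyl transfer to the new tertiary oxygen, while the hindered trisubstituted benzyl enol ether should be too weak a nucleophile to compete at −78 °C.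

Step 7
Reactants: 17
Product: 19 hydroxy dione (C9 enol form), via silylated dione 18 (not isolated)
Conditions: LiN(SiMe3)2 (2.3 equiv), THF, −78 → −20 °C; then K2CO3 (0.3 equiv), MeOH, 0 °C → rt; AcOH quench
Reagents that add atoms: none
Why: Intramolecular Claisen (Dieckmann‑type) acylation in which only the C5 enolate can reach the ester (five‑membered ring, whereas the C7 enolate would give a three‑membered ring) and deprotonation of the acidic 1,3‑dione drives the closure, after which methanolysis frees the C8 hydroxyl; C4 and C8 are not enolisable and keep their configuration.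

Step 8
Reactants: 19; 20 1,1'‑carbonyldiimidazole
Product: 21 cyclic enol carbonate (O8 and the C9 enol oxygen joined by C=O)
Conditions: CDI (1.3 equiv), DMAP (5 mol %), CH2Cl2, 0 °C → rt
Reagents that add atoms: 1,1'‑carbonyldiimidazole, O=C(n1ccnc1)n1ccnc1
Why: O‑Acylation of the acidic dione enol by carbonyldiimidazole and ring closure by the neighbouring tertiary C8 hydroxyl give the five‑membered carbonate, and because acyl transfer between the two enol oxygens is reversible and only O9 can close a ring with O8, the enol double bond is fixed as C5=C9.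

Step 9
Reactants: 21
Product: 22 cyclobutane photoadduct (four‑membered ring C5–C9–C10–C1 fused cis to the cyclopentanone at C5–C9, to ring A at C5–C1 and, through C8–C9, to the dioxolanone; C1 methyl syn to C6; benzyloxy on C10 anti to the C1 methyl)
Conditions: hν (λ ≥ 300 nm, Pyrex filter, medium‑pressure Hg lamp), degassed MeCN (5 mM), 0 °C
Reagents that add atoms: none
Why: n→π* excitation of the 3‑acyloxy‑enone (C6=O, C5=C9) and intersystem crossing give the enone triplet, which bonds C5 to C1 and then collapses the resulting 1,4‑biradical (C9/C10) to the C9–C10 bond. The closest known reaction type is the intramolecular de Mayo‑type [2+2] photocycloaddition of enol esters of 2‑(pent‑4‑enyl)cycloalkane‑1,3‑diones, here with an enol ether as the alkene partner. Ring A (C1–C5) closes in the 5‑exo mode (1,5‑closure, rule of five) through the three‑atom tether C2–C3–C4 and the cyclobutane closes by 4‑exo radical recombination, so the straight and not the crossed adduct is expected. C9, C5 and C1 are controlled by C8 through the carbonate ring: only addition to the enone face syn to the C8 methyl leaves the dioxolanone cis‑fused, and the two cis fusions at the cyclobutane then place the C1 methyl syn to C6, which is the 1R configuration of the target, while C4 is a spectator whose isopropyl group has to lie on the concave face. C10 is set in the biradical collapse, where the benzyloxy group should take the position anti to quaternary C8 and the C1 methyl (syn to O9), so both geometric isomers of the enol ether converge on the 10R epimer. The step needs enol regiocontrol and π‑face control, both secured by the carbonate tether (C9 and not C6 is the enol carbon, and biradicals that could close only to a trans‑fused dioxolanone revert to 21), and it delivers a cyclobutane with three quaternary carbons whose strain drives step 10.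

Step 10
Reactants: 22
Product: 24 10α‑(benzyloxy)‑8α‑hydroxy‑4β‑(triethylsilyloxy)‑5αH‑daucane‑6,9‑dione, via cyclobutanediol 23 (not isolated)
Conditions: LiOH·H2O (3 equiv), THF/H2O (3:1), 0 °C → rt
Reagents that add atoms: none
Why: Hydrolysis of the carbonate frees the C9 cyclobutanol, whose alkoxide undergoes retro‑aldol cleavage of C5–C9 (de Mayo fragmentation) driven by release of ring strain and so converts the dione ring plus C1 and C10 into ring B; C5 is set by protonation under equilibrating conditions, where the trans ring fusion should be favoured because C6 then lies on the face of the O4 silyloxy group and not of the isopropyl group, and hydroxide rather than methoxide is used so that no carbonate leaving group remains on O8.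

Step 11
Reactants: 24; 25 tert‑butyldimethylsilyl trifluoromethanesulfonate
Product: 26 10α‑(benzyloxy)‑8α‑(tert‑butyldimethylsilyloxy)‑4β‑(triethylsilyloxy)‑5αH‑daucane‑6,9‑dione
Conditions: tBuMe2SiOTf (1.3 equiv), 2,6‑lutidine, CH2Cl2, −78 → 0 °C
Reagents that add atoms: tert‑butyldimethylsilyl trifluoromethanesulfonate, CC(C)(C)[Si](C)(C)OS(=O)(=O)C(F)(F)F
Why: Silyl triflate silylation of the tertiary α‑ketol hydroxyl masks O8 so that it cannot direct hydride to C6 or C9 in step 13, and the bulky group later shields the α face of C9.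

Step 12
Reactants: 26
Product: 27 10α‑(benzyloxy)‑8α‑(tert‑butyldimethylsilyloxy)‑4β‑hydroxy‑5αH‑daucane‑6,9‑dione
Conditions: HF·pyridine, pyridine, THF, 0 °C
Reagents that add atoms: none
Why: Buffered fluoride desilylation cleaves the triethylsilyl ether much faster than the tert‑butyldimethylsilyl ether and frees the C4 hydroxyl as the directing group.

Step 13
Reactants: 27
Product: 28 10α‑(benzyloxy)‑8α‑(tert‑butyldimethylsilyloxy)‑4β,6α‑dihydroxy‑5αH‑daucan‑9‑one
Conditions: Me4NBH(OAc)3, MeCN/AcOH (1:1), −30 → 0 °C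
Reagents that add atoms: none
Why: Hydroxyl‑directed reduction (Evans–Saksena), in which the alkoxy‑borohydride formed at O4 delivers hydride intramolecularly to the C6 carbonyl from the β face on which O4 lies, giving the 1,3‑anti diol with the 6α (6R) hydroxyl, while the C9 ketone has no free hydroxyl within reach and is inert to this mild reagent.

Step 14
Reactants: 28
Product: 29 8α‑(tert‑butyldimethylsilyloxy)‑4β,6α,10α‑trihydroxy‑5αH‑daucan‑9‑one
Conditions: H2 (1 atm), Pd(OH)2/C, EtOAc, rt
Reagents that add atoms: none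
Why: Hydrogenolysis of the benzyl ether frees the C10 hydroxyl at a stage where no other reducible group is present.

Step 15
Reactants: 29; 30 angelic acid
Product: 31 6α,10α‑bis(angeloyloxy)‑8α‑(tert‑butyldimethylsilyloxy)‑4β‑hydroxy‑5αH‑daucan‑9‑one
Conditions: angelic acid (6 equiv), 2,4,6‑trichlorobenzoyl chloride (6 equiv), Et3N, toluene, rt, 2 h; then 29, 80 °C
Reagents that add atoms: angelic acid, C/C=C(/C)C(=O)O
Why: Yamaguchi‑type esterification through the mixed anhydride acylates both secondary hydroxyls (C6 and the C10 α‑ketol) without the nucleophilic catalysis that isomerises angelate to tiglate, the tertiary C4 hydroxyl being too hindered to react and O9 being differentiated from O10 because C9 is still a ketone.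

Step 16
Reactants: 31
Product: 32 6α,10α‑bis(angeloyloxy)‑8α‑(tert‑butyldimethylsilyloxy)‑5αH‑daucane‑4β,9α‑diol
Conditions: NaBH4, CeCl3·7H2O, MeOH/THF, −78 → −40 °C; AcOH quench at −40 °C
Reagents that add atoms: none
Why: Borohydride reduction under steric (Felkin‑type) control, in which the α face of C9 is flanked by the O8 silyloxy and O10 angeloyloxy groups so that hydride should add from the β face between the C8 methyl and H‑10 and give the 9α (9R) alcohol, low temperature and acidic quench being meant to prevent acyl migration from O10 to O9.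

Step 17
Reactants: 32
Product: 33 target, (1R,4S,5R,6R,8S,9R,10R)‑6,10‑bis(angeloyloxy)daucane‑4,8,9‑triol (CNP0194216.1)
Conditions: HF·pyridine, THF, 0 °C → rt
Reagents that add atoms: none
Why: Fluoride cleavage of the tert‑butyldimethylsilyl ether under mildly acidic conditions leaves the angelates and their Z geometry untouched and does not promote acyl migration.

**Compound list**

1 | (R)‑terpinen‑4‑ol, (1R)‑4‑methyl‑1‑(propan‑2‑yl)cyclohex‑3‑en‑1‑ol | CC1=CC[C@@](O)(C(C)C)CC1 | starting material
2 | triethylsilyl trifluoromethanesulfonate | CC[Si](CC)(CC)OS(=O)(=O)C(F)(F)F | starting material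
3 | (R)‑triethyl{[4‑methyl‑1‑(propan‑2‑yl)cyclohex‑3‑en‑1‑yl]oxy}silane | CC1=CC[C@@](O[Si](CC)(CC)CC)(C(C)C)CC1 | intermediate
4 | ozone | [O-][O+]=O | starting material
5 | methanol | CO | starting material
6 | 7‑hydroperoxy‑7‑methoxy‑5‑(propan‑2‑yl)‑5‑(triethylsilyloxy)heptan‑2‑one (C5 as in 1; C7 a mixture) | COC(OO)C[C@@](O[Si](CC)(CC)CC)(C(C)C)CCC(C)=O | intermediate
7 | methyl (R)‑6‑oxo‑3‑(propan‑2‑yl)‑3‑(triethylsilyloxy)heptanoate | COC(=O)C[C@@](O[Si](CC)(CC)CC)(C(C)C)CCC(C)=O | intermediate
8 | (benzyloxymethyl)triphenylphosphonium chloride | [Cl-].c1ccc(cc1)[P+](COCc1ccccc1)(c1ccccc1)c1ccccc1 | starting material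
9 | methyl (R)‑7‑(benzyloxy)‑6‑methyl‑3‑(propan‑2‑yl)‑3‑(triethylsilyloxy)hept‑6‑enoate (E/Z) | COC(=O)C[C@@](O[Si](CC)(CC)CC)(C(C)C)CCC(C)=COCc1ccccc1 | intermediate
10 | N,O‑dimethylhydroxylamine hydrochloride | CNOC.Cl | starting material
11 | methylmagnesium bromide | C[Mg]Br | starting material
12 | (R)‑7‑(benzyloxy)‑N‑methoxy‑N,6‑dimethyl‑3‑(propan‑2‑yl)‑3‑(triethylsilyloxy)hept‑6‑enamide (Weinreb amide) | CON(C)C(=O)C[C@@](O[Si](CC)(CC)CC)(C(C)C)CCC(C)=COCc1ccccc1 | intermediate
13 | (R)‑8‑(benzyloxy)‑7‑methyl‑4‑(propan‑2‑yl)‑4‑(triethylsilyloxy)oct‑7‑en‑2‑one | CC(=O)C[C@@](O[Si](CC)(CC)CC)(C(C)C)CCC(C)=COCc1ccccc1 | intermediate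
14 | chlorotrimethylsilane | C[Si](C)(C)Cl | starting material
15 | (R)‑8‑(benzyloxy)‑7‑methyl‑4‑(propan‑2‑yl)‑4‑(triethylsilyloxy)‑2‑(trimethylsilyloxy)octa‑1,7‑diene | C=C(O[Si](C)(C)C)C[C@@](O[Si](CC)(CC)CC)(C(C)C)CCC(C)=COCc1ccccc1 | intermediate
16 | methyl pyruvate | COC(=O)C(C)=O | starting material
17 | methyl (2S,6R)‑10‑(benzyloxy)‑2,9‑dimethyl‑4‑oxo‑6‑(propan‑2‑yl)‑6‑(triethylsilyloxy)‑2‑(trimethylsilyloxy)dec‑9‑enoate | COC(=O)[C@@](C)(O[Si](C)(C)C)CC(=O)C[C@@](O[Si](CC)(CC)CC)(C(C)C)CCC(C)=COCc1ccccc1 | intermediate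
18 | O8‑trimethylsilyl ether of 19 (formed as its lithium enolate; C9 enol drawn) | O=C1C[C@](C)(O[Si](C)(C)C)C(O)=C1[C@@](O[Si](CC)(CC)CC)(C(C)C)CCC(C)=COCc1ccccc1 | intermediate
19 | (4S)‑4‑hydroxy‑4‑methylcyclopentane‑1,3‑dione bearing at C2 (daucane C5) the group C(OSiEt3)(iPr)CH2CH2C(CH3)=CH–OCH2Ph; C9 enol drawn | O=C1C[C@](C)(O)C(O)=C1[C@@](O[Si](CC)(CC)CC)(C(C)C)CCC(C)=COCc1ccccc1 | intermediate
20 | 1,1'‑carbonyldiimidazole | O=C(n1ccnc1)n1ccnc1 | starting material
21 | cyclic enol carbonate of 19 (1,3‑dioxol‑2‑one fused at C8–C9 to the cyclopentenone; C5=C9, C6=O; 8S) | O=C1C[C@]2(C)OC(=O)OC2=C1[C@@](O[Si](CC)(CC)CC)(C(C)C)CCC(C)=COCc1ccccc1 | intermediate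
22 | cyclobutane photoadduct (C5–C9–C10–C1 ring; all ring fusions cis; 10‑OBn anti to the C1 methyl) | O=C1C[C@]2(C)OC(=O)O[C@@]23[C@H](OCc5ccccc5)[C@]4(C)CC[C@](O[Si](CC)(CC)CC)(C(C)C)[C@]134 | intermediate
23 | cyclobutane‑8,9‑diol from hydrolysis of 22 | O=C1C[C@](C)(O)[C@@]2(O)[C@H](OCc4ccccc4)[C@]3(C)CC[C@](O[Si](CC)(CC)CC)(C(C)C)[C@]123 | intermediate
24 | 10α‑(benzyloxy)‑8α‑hydroxy‑4β‑(triethylsilyloxy)‑5αH‑daucane‑6,9‑dione | O=C1C[C@](C)(O)C(=O)[C@H](OCc3ccccc3)[C@]2(C)CC[C@](O[Si](CC)(CC)CC)(C(C)C)[C@@H]12 | intermediate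
25 | tert‑butyldimethylsilyl trifluoromethanesulfonate | CC(C)(C)[Si](C)(C)OS(=O)(=O)C(F)(F)F | starting material
26 | 10α‑(benzyloxy)‑8α‑(tert‑butyldimethylsilyloxy)‑4β‑(triethylsilyloxy)‑5αH‑daucane‑6,9‑dione | O=C1C[C@](C)(O[Si](C)(C)C(C)(C)C)C(=O)[C@H](OCc3ccccc3)[C@]2(C)CC[C@](O[Si](CC)(CC)CC)(C(C)C)[C@@H]12 | intermediate
27 | 10α‑(benzyloxy)‑8α‑(tert‑butyldimethylsilyloxy)‑4β‑hydroxy‑5αH‑daucane‑6,9‑dione | O=C1C[C@](C)(O[Si](C)(C)C(C)(C)C)C(=O)[C@H](OCc3ccccc3)[C@]2(C)CC[C@](O)(C(C)C)[C@@H]12 | intermediate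
28 | 10α‑(benzyloxy)‑8α‑(tert‑butyldimethylsilyloxy)‑4β,6α‑dihydroxy‑5αH‑daucan‑9‑one | O[C@@H]1C[C@](C)(O[Si](C)(C)C(C)(C)C)C(=O)[C@H](OCc3ccccc3)[C@]2(C)CC[C@](O)(C(C)C)[C@@H]12 | intermediate
29 | 8α‑(tert‑butyldimethylsilyloxy)‑4β,6α,10α‑trihydroxy‑5αH‑daucan‑9‑one | O[C@@H]1C[C@](C)(O[Si](C)(C)C(C)(C)C)C(=O)[C@H](O)[C@]2(C)CC[C@](O)(C(C)C)[C@@H]12 | intermediate
30 | angelic acid, (Z)‑2‑methylbut‑2‑enoic acid | C/C=C(/C)C(=O)O | starting material
31 | 6α,10α‑bis(angeloyloxy)‑8α‑(tert‑butyldimethylsilyloxy)‑4β‑hydroxy‑5αH‑daucan‑9‑one | C/C=C(/C)C(=O)O[C@@H]1C[C@](C)(O[Si](C)(C)C(C)(C)C)C(=O)[C@H](OC(=O)/C(C)=C\C)[C@]2(C)CC[C@](O)(C(C)C)[C@@H]12 | intermediate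
32 | 6α,10α‑bis(angeloyloxy)‑8α‑(tert‑butyldimethylsilyloxy)‑5αH‑daucane‑4β,9α‑diol | C/C=C(/C)C(=O)O[C@@H]1C[C@](C)(O[Si](C)(C)C(C)(C)C)[C@H](O)[C@H](OC(=O)/C(C)=C\C)[C@]2(C)CC[C@](O)(C(C)C)[C@@H]12 | intermediate
33 | (1R,4S,5R,6R,8S,9R,10R)‑6,10‑bis(angeloyloxy)daucane‑4,8,9‑triol (CNP0194216.1) | C/C=C(/C)C(=O)O[C@@H]1C[C@](C)(O)[C@H](O)[C@H](OC(=O)/C(C)=C\C)[C@]2(C)CC[C@](O)(C(C)C)[C@@H]12 | target

**Totals**

Total step count: 17. Longest linear sequence: 17 steps (from 1).

**Steps most likely to fail**

Step 9. What may go wrong: the excited enol carbonate may undergo 1,3‑acyl shift or lose CO2, and the very congested 1,4‑biradical may revert to 21 faster than it closes, so that photodecomposition outruns cycloaddition. The fallback sets out from 19 and comes back at 27; it runs the same cycloaddition on a vinylogous‑ester‑type chromophore that cannot rearrange by acyl shift and is opened by fluoride instead of base. Dione 19 with tBu2Si(OTf)2 and 2,6‑lutidine in CH2Cl2 should give the cyclic di‑tert‑butylsilylene enol ether F1, in which silicon bridges O8 and the C9 enol oxygen as the carbonate does in 21. Irradiation under the conditions of step 9 should give the silylene‑bridged cyclobutane F2 by the same stereochemical logic. HF·pyridine in THF then cleaves the silylene and the triethylsilyl ether, the freed cyclobutanol fragments by retro‑aldol and, after brief equilibration with DBU, the dihydroxy diketone F3 results. Selective silylation of the less hindered O8 (tBuMe2SiOTf, 2,6‑lutidine, −78 °C) returns to 27.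

Step 10. What may go wrong: kinetic C‑protonation of the C5 enolate from the less hindered β face gives the cis ring fusion, and with the silyl ether on O4 equilibration to the trans isomer may be slow or incomplete; long exposure to base may also start β‑elimination of the O4 silyloxy group or retro‑aldol cleavage at C7–C8. The fallback sets out from 22 and comes back at 27; it corrects the ring fusion later, under hydrogen‑bond control. Short hydrolysis of 22 (LiOH·H2O, THF/H2O, −10 °C, immediate buffering) should give the diketone rich in the cis‑fused C5 epimer F4. Silylation of O8 as in step 11 gives the bis‑silyl ether F5, and removal of the triethylsilyl group as in step 12 gives the hydroxy ketone F6. With catalytic DBU in toluene, F6 should equilibrate at C5 to 27, because only in the trans‑fused isomer are O4–H and the C6 carbonyl cis on ring A and able to form a hydrogen bond.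

Step 7. What may go wrong: β‑elimination of the C8 silyloxy group from the C7 enolate (or of the O4 silyloxy group from the C5 enolate) may be faster than attack of the hindered C5 enolate on the hindered ester. The fallback sets out from 17 and comes back at 19; it closes the ring by aldol addition to an aldehyde, a much better acceptor than the ester, and then oxidises. iBu2AlH (CH2Cl2, −78 → 0 °C) reduces ester and ketone of 17 to the diol F7, and Dess–Martin periodinane gives the keto aldehyde F8. Catalytic DBU (CH2Cl2, 0 °C) should close the five‑membered ring by attack of the C5 enolate on the non‑enolisable aldehyde and give the β‑hydroxy ketone F9 (the C7 enolate cannot cyclise). Dess–Martin oxidation of F9 gives the silylated dione 18, which is desilylated as in step 7 (K2CO3, MeOH) to 19.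

**Further compounds**

F1 | step 9 | O8,O9‑di‑tert‑butylsilylene enol ether of dione 19 | O=C1C[C@]2(C)O[Si](C(C)(C)C)(C(C)(C)C)OC2=C1[C@@](O[Si](CC)(CC)CC)(C(C)C)CCC(C)=COCc1ccccc1
F2 | step 9 | silylene‑bridged cyclobutane photoadduct (silicon analogue of 22) | O=C1C[C@]2(C)O[Si](C(C)(C)C)(C(C)(C)C)O[C@@]23[C@H](OCc5ccccc5)[C@]4(C)CC[C@](O[Si](CC)(CC)CC)(C(C)C)[C@]134
F3 | step 9 | 10α‑(benzyloxy)‑4β,8α‑dihydroxy‑5αH‑daucane‑6,9‑dione | O=C1C[C@](C)(O)C(=O)[C@H](OCc3ccccc3)[C@]2(C)CC[C@](O)(C(C)C)[C@@H]12
F4 | step 10 | 5‑epi‑24 (cis‑fused, H‑5 β) | O=C1C[C@](C)(O)C(=O)[C@H](OCc3ccccc3)[C@]2(C)CC[C@](O[Si](CC)(CC)CC)(C(C)C)[C@H]12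
F5 | step 10 | 5‑epi‑26 | O=C1C[C@](C)(O[Si](C)(C)C(C)(C)C)C(=O)[C@H](OCc3ccccc3)[C@]2(C)CC[C@](O[Si](CC)(CC)CC)(C(C)C)[C@H]12
F6 | step 10 | 5‑epi‑27 | O=C1C[C@](C)(O[Si](C)(C)C(C)(C)C)C(=O)[C@H](OCc3ccccc3)[C@]2(C)CC[C@](O)(C(C)C)[C@H]12
F7 | step 7 | diol from reduction of 17 (C6 carbinol a mixture) | OC[C@@](C)(O[Si](C)(C)C)CC(O)C[C@@](O[Si](CC)(CC)CC)(C(C)C)CCC(C)=COCc1ccccc1
F8 | step 7 | keto aldehyde (C9 aldehyde, C6 ketone) | O=C[C@@](C)(O[Si](C)(C)C)CC(=O)C[C@@](O[Si](CC)(CC)CC)(C(C)C)CCC(C)=COCc1ccccc1
F9 | step 7 | 3‑hydroxycyclopentanone aldol (C5 and C9 mixtures) | O=C1C[C@](C)(O[Si](C)(C)C)C(O)C1[C@@](O[Si](CC)(CC)CC)(C(C)C)CCC(C)=COCc1ccccc1
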